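**Retrosynthetic overview**

- Feature: in ring A and in ring B the two bromines sit at C4 and C6 (C1 = bridging oxygen, C2 = OMe on ring A, OH on ring B), on either side of the lone C5–H. That C5 is para to the C2 oxygen and meta to the bridging oxygen, so an NH2 placed there is ortho to both bromine-bearing carbons and can be deleted afterwards.
- Last disconnections: the O–benzyl bond on ring B, then the two C5–N bonds (reductive deamination).
- Key disconnection: all four C–Br bonds, made in one operation by Br2 on a bis-aniline. The diaryl ether already exists at that point, so no coupling to a doubly ortho-substituted ring is needed.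
- The bis-aniline comes from a dinitro diaryl ether, assembled by copper-catalysed C1–O coupling of 2-methoxy-5-nitrophenol with 1-(benzyloxy)-2-bromo-4-nitrobenzene.
- No ring is formed at any stage; both benzene rings are bought as nitrophenols.

Key step: step 4

Remark on the chemistry: the two nitrogen atoms are brought in with the purchasable building blocks 2-bromo-4-nitrophenol and 2-methoxy-5-nitrophenol, so their position para to the C2 oxygen is fixed by constitution and not by a nitration of the assembled ether.

**Route**

Step 1
Reactants: 1 2-bromo-4-nitrophenol; 2 benzyl bromide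
Product: 3 1-(benzyloxy)-2-bromo-4-nitrobenzene
Conditions: K2CO3, DMF, 60 °C
Reagents that add atoms: benzyl bromide (2), BrCc1ccccc1
Why: Williamson ether synthesis, an SN2 O-alkylation of an acidic nitrophenoxide by a reactive benzylic bromide, in which the aryl bromide and the nitro group are inert.

Step 2
Reactants: 3 1-(benzyloxy)-2-bromo-4-nitrobenzene; 4 2-methoxy-5-nitrophenol
Product: 5 1-(benzyloxy)-2-(2-methoxy-5-nitrophenoxy)-4-nitrobenzene
Conditions: CuI (10 mol %), picolinic acid (20 mol %), K3PO4, DMSO, 100 °C, argon
Reagents that add atoms: none
Why: Ullmann-type copper-catalysed diaryl ether coupling, in which the nitro group speeds activation of the C–Br bond, the phenoxide (a guaiacol with a meta acceptor, of the isovanillin type) is still nucleophilic enough under picolinate ligation, and the bromide lies meta to its nitro group so no uncatalysed SNAr can give another constitution.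

Step 3
Reactants: 5 1-(benzyloxy)-2-(2-methoxy-5-nitrophenoxy)-4-nitrobenzene
Product: 6 3-(5-amino-2-methoxyphenoxy)-4-(benzyloxy)aniline
Conditions: Fe powder, NH4Cl, EtOH/H2O, 80 °C
Reagents that add atoms: none
Why: Béchamp-type reduction of both nitro groups by Fe in a near-neutral medium, which should leave the benzyl ether intact where hydrogenolysis over a palladium catalyst would not.

Step 4
Reactants: 6 3-(5-amino-2-methoxyphenoxy)-4-(benzyloxy)aniline; 7 bromine
Product: 8 3-(3-amino-2,4-dibromo-6-methoxyphenoxy)-4-(benzyloxy)-2,6-dibromoaniline
Conditions: Br2 (4.0 equiv, added dropwise in AcOH), NaOAc (4.4 equiv), AcOH, 10–15 °C → rt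
Reagents that add atoms: bromine (7), BrBr
Why: Electrophilic aromatic substitution through Wheland intermediates, in which the free NH2 at C5 is the strongest donor on each ring and, with its para position (C2) blocked by the alkoxy group, sends bromine to both ortho carbons, C4 and C6. These two carbons are also para and ortho to the bridging oxygen at C1, so two donors reinforce each other there, whereas the only other open site, C3, is activated by the C2 alkoxy group alone and is meta to both the amine and the bridging oxygen. The closest known reaction is the 2,6-dibromination of 4-alkoxyanilines with Br2 in acetic acid, the first stage of the classical preparation of 3,5-dibromoanisole. No ring is closed and no stereocentre is created. The step needs C4/C6 over C3 on both rings and substitution over oxidation of the aminoarene: NaOAc keeps the amines unprotonated and takes up the HBr that could attack the benzyl ether, each ring is deactivated once it carries two bromines, and the bromine is limited to four equivalents and added cold.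

Step 5
Reactants: 8 3-(3-amino-2,4-dibromo-6-methoxyphenoxy)-4-(benzyloxy)-2,6-dibromoaniline
Product: 10 1-(benzyloxy)-3,5-dibromo-2-(2,4-dibromo-6-methoxyphenoxy)benzene, via bis-diazonium bis(hydrogen sulfate) 9 (not isolated)
Conditions: NaNO2, H2SO4, AcOH, 0–5 °C; then 50% aq. H3PO2, 0 °C → rt
Reagents that add atoms: none
Why: Diazotisation of the two weakly basic, doubly ortho-brominated amines by nitrosylsulfuric acid followed by hydrodediazoniation with hypophosphorous acid, the classical reductive deamination, which should replace each N2 group by hydrogen without touching the C–Br bonds or the ethers at this temperature.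

Step 6
Reactants: 10 1-(benzyloxy)-3,5-dibromo-2-(2,4-dibromo-6-methoxyphenoxy)benzene
Product: 12 3,5-dibromo-2-(2,4-dibromo-6-methoxyphenoxy)phenol, via aryl dichloroborinate 11 (not isolated)
Conditions: BCl3 (1 M in CH2Cl2), pentamethylbenzene, CH2Cl2, −78 °C; then MeOH, aqueous work-up
Reagents that add atoms: none
Why: Lewis-acid debenzylation by BCl3 with pentamethylbenzene as a non-basic Friedel–Crafts trap for the benzyl cation, which should cleave the benzyl ether at low temperature while sparing the aryl methyl ether, the diaryl ether and the four C–Br bonds that hydrogenolysis would remove.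

**Compound list**

1 | 2-bromo-4-nitrophenol | Oc1ccc(cc1Br)[N+](=O)[O-] | starting material
2 | benzyl bromide | BrCc1ccccc1 | starting material
3 | 1-(benzyloxy)-2-bromo-4-nitrobenzene | O=[N+]([O-])c1ccc(OCc2ccccc2)c(Br)c1 | intermediate
4 | 2-methoxy-5-nitrophenol | COc1ccc(cc1O)[N+](=O)[O-] | starting material
5 | 1-(benzyloxy)-2-(2-methoxy-5-nitrophenoxy)-4-nitrobenzene | COc1ccc([N+](=O)[O-])cc1Oc1cc([N+](=O)[O-])ccc1OCc1ccccc1 | intermediate
6 | 3-(5-amino-2-methoxyphenoxy)-4-(benzyloxy)aniline | COc1ccc(N)cc1Oc1cc(N)ccc1OCc1ccccc1 | intermediate
7 | bromine | BrBr | starting material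
8 | 3-(3-amino-2,4-dibromo-6-methoxyphenoxy)-4-(benzyloxy)-2,6-dibromoaniline | COc1cc(Br)c(N)c(Br)c1Oc1c(Br)c(N)c(Br)cc1OCc1ccccc1 | intermediate
9 | 3-(benzyloxy)-2-(2,4-dibromo-3-diazonio-6-methoxyphenoxy)-4,6-dibromobenzenediazonium bis(hydrogen sulfate) | COc1cc(Br)c([N+]#N)c(Br)c1Oc1c(Br)c([N+]#N)c(Br)cc1OCc1ccccc1.OS(=O)(=O)[O-].OS(=O)(=O)[O-] | intermediate
10 | 1-(benzyloxy)-3,5-dibromo-2-(2,4-dibromo-6-methoxyphenoxy)benzene | COc1cc(Br)cc(Br)c1Oc1c(Br)cc(Br)cc1OCc1ccccc1 | intermediate
11 | 3,5-dibromo-2-(2,4-dibromo-6-methoxyphenoxy)phenyl dichloroborinate | COc1cc(Br)cc(Br)c1Oc1c(OB(Cl)Cl)cc(Br)cc1Br | intermediate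
12 | 3,5-dibromo-2-(2,4-dibromo-6-methoxyphenoxy)phenol | COc1cc(Br)cc(Br)c1Oc1c(O)cc(Br)cc1Br | target

**Totals**

Total step count: 6. Longest linear sequence: 6 steps (from 1 to 12).

**Steps most likely to fail**

1. Step 4 (key step). Bromine may oxidise the electron-rich aminoarene rings instead of substituting them. The two rings may also be halogenated unevenly, with a further bromine entering one ring at C3 while the other ring is still incomplete.
   Fallback: the halogenation is done one ring at a time, so that only one amino-activated ring meets bromine in each operation. It sets out from 3 and comes back at 8. Bromide 3 is coupled with purchased 5-amino-2-methoxyphenol (COc1ccc(N)cc1O) under the CuI/picolinic acid/K3PO4/DMSO conditions, which are known to arylate the oxygen of 3-aminophenols in preference to nitrogen. This should give 3-[2-(benzyloxy)-5-nitrophenoxy]-4-methoxyaniline F1. Two equivalents of Br2 with NaOAc in AcOH should brominate only the amino-bearing ring A, ring B being deactivated by its nitro group, to give 3-[2-(benzyloxy)-5-nitrophenoxy]-2,6-dibromo-4-methoxyaniline F2. Reduction of the nitro group with Fe and NH4Cl should then give 3-[5-amino-2-(benzyloxy)phenoxy]-2,6-dibromo-4-methoxyaniline F3. A second treatment with two equivalents of Br2 and NaOAc in AcOH, now with ring A deactivated by its two bromines, should lead to 8.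

2. Step 2. The C–O coupling may be slow because the nitrophenoxide is a weak nucleophile and the bromide is ortho-substituted. At the temperature then needed, benzyl transfer from the activated nitrophenyl benzyl ether to the phenoxide and hydrodebromination may take over.
   Fallback: the bridging C–O bond is made by SNAr and the second nitrogen is introduced afterwards. It sets out from 4 and comes back at 5. Phenol 4 and 2-fluorobenzaldehyde (K2CO3, DMF, 130 °C) should give 2-(2-methoxy-5-nitrophenoxy)benzaldehyde F4 by substitution of the fluoride ortho to the formyl group. Baeyer–Villiger oxidation with mCPBA in CH2Cl2 should give 2-(2-methoxy-5-nitrophenoxy)phenyl formate F5. Hydrolysis with KOH in MeOH/H2O should give 2-(2-methoxy-5-nitrophenoxy)phenol F6. Benzylation with 2 and K2CO3 in DMF should give 1-(benzyloxy)-2-(2-methoxy-5-nitrophenoxy)benzene F7. Mononitration with HNO3 in AcOH should then give 5: ring A is deactivated by its nitro group, and on ring B the benzyloxy group is a far stronger para director than the nitroaryloxy group.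

3. Step 5. The double diazotisation may stay incomplete, because both amines are weakly basic and doubly ortho-brominated and the lipophilic substrate dissolves poorly in the acid. The diazonium groups may be hydrolysed, and the benzyl ether may be lost in the strong acid.
   Fallback: the deamination is moved from aqueous diazonium chemistry to a one-pot, acid-free radical-chain process. It sets out from 8 and comes back at 10. tert-Butyl nitrite in DMF at 60 °C nitrosates each amine in homogeneous solution, the diazo species loses N2, and the aryl radical takes a hydrogen atom from the solvent. This is known for polyhalogenated anilines and makes no new isolable compound.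

**Further compounds**

F1 | step 4 | 3-[2-(benzyloxy)-5-nitrophenoxy]-4-methoxyaniline | COc1ccc(N)cc1Oc1cc([N+](=O)[O-])ccc1OCc1ccccc1
F2 | step 4 | 3-[2-(benzyloxy)-5-nitrophenoxy]-2,6-dibromo-4-methoxyaniline | COc1cc(Br)c(N)c(Br)c1Oc1cc([N+](=O)[O-])ccc1OCc1ccccc1
F3 | step 4 | 3-[5-amino-2-(benzyloxy)phenoxy]-2,6-dibromo-4-methoxyaniline | COc1cc(Br)c(N)c(Br)c1Oc1cc(N)ccc1OCc1ccccc1
F4 | step 2 | 2-(2-methoxy-5-nitrophenoxy)benzaldehyde | COc1ccc([N+](=O)[O-])cc1Oc1ccccc1C=O
F5 | step 2 | 2-(2-methoxy-5-nitrophenoxy)phenyl formate | COc1ccc([N+](=O)[O-])cc1Oc1ccccc1OC=O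
F6 | step 2 | 2-(2-methoxy-5-nitrophenoxy)phenol | COc1ccc([N+](=O)[O-])cc1Oc1ccccc1O
F7 | step 2 | 1-(benzyloxy)-2-(2-methoxy-5-nitrophenoxy)benzene | COc1ccc([N+](=O)[O-])cc1Oc1ccccc1OCc1ccccc1
F0 | step 5 | none | none
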